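**Retrosynthetic overview**
1. (R)-Carvone supplies ring B (C5–C10), C17 and, through its isopropenyl group, C4, C18 and C19; MeI (C20), allyl bromide (C1–C3), 3-(2-iodoethyl)-2,5-dihydrofuran (C11–C16, from enyne metathesis) and an acetyl group complete the skeleton.
2. Last disconnection: the C3–C4 bond of ring A (C4, C3, C2, C1, C10, C5), leading back to the ring-A-seco α-methylene-γ-lactone 32 with a 3-bromopropyl chain on C10.
3. Enabling feature: C4 is the α-carbon of the 19,6-lactone (ring C4–C19–O–C6–C5, cis-fused to ring B) and stands 1,3 to C10 across C5. An exocyclic C4=C18 alkene conjugated to C19 is therefore a latent, regiospecific C4 enolate: hydride addition at C18 and 6-exo-tet alkylation at C3 create C18H3, the quaternary C4 and ring A in one operation.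
4. Earlier disconnections: γ-lactone by oxidative α-lactonisation of the C19 acid onto C6; spiro-tetrahydrofuran by 5-exo opening of a C13–C14 epoxide by O9; O7/O8 by hydroxyl-directed dihydroxylation; C9–C11 by 1,2-addition; C10 by two enolate alkylations.
5. Order of ring formation: dihydrofuran ring (step 2), ring B (from carvone), spiro-tetrahydrofuran (step 17), γ-lactone (step 18), ring A last (step 20).

Key step: step 20

Remark: labdane numbering is used; compounds lacking the C3–C4 bond are named as 3,4-seco-labdanes; β is the face of ring B that carries the C10 methyl (C20), and from 17 onward all compounds have 5α-H, 10β-CH3 and C11 α.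

**Step 1**
Reactants: 1 prop-2-yn-1-ol; 2 3-bromoprop-1-ene (allyl bromide)
Product: 3 3-(prop-2-yn-1-yloxy)prop-1-ene
Conditions: 50% aq. NaOH, Bu4NHSO4 (cat.), 0 °C → rt
Reagents that add atoms: none
Why: Williamson ether synthesis under phase transfer, SN2 of the propargyl alkoxide on the allylic bromide; no stereocentre is formed.

**Step 2**
Reactants: 3 3-(prop-2-yn-1-yloxy)prop-1-ene
Product: 4 3-ethenyl-2,5-dihydrofuran
Conditions: Grubbs I catalyst (cat.), ethylene (1 atm), CH2Cl2, rt
Reagents that add atoms: none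
Why: Ring-closing enyne metathesis (exo mode) of the 1,6-enyne should close the 2,5-dihydrofuran ring and leave the 1,3-diene; no stereocentre.

**Step 3**
Reactants: 4 3-ethenyl-2,5-dihydrofuran
Product: 6 2-(2,5-dihydrofuran-3-yl)ethan-1-ol, via B-alkyl-9-BBN 5 (not isolated)
Conditions: 9-BBN, THF, 0 °C → rt; then NaOH, H2O2, 0 °C
Reagents that add atoms: hydrogen peroxide, OO
Why: Hydroboration–oxidation; 9-BBN should add anti-Markovnikov at the monosubstituted vinyl terminus and leave the trisubstituted ring alkene; no stereocentre.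

**Step 4**
Reactants: 6 2-(2,5-dihydrofuran-3-yl)ethan-1-ol
Product: 7 3-(2-iodoethyl)-2,5-dihydrofuran
Conditions: PPh3, imidazole, I2, CH2Cl2, 0 °C → rt
Reagents that add atoms: iodine, II
Why: Appel-type iodination of a primary alcohol (SN2 on the alkoxyphosphonium ion); no stereocentre.

**Step 5**
Reactants: 8 (R)-(−)-carvone
Product: 9 (5R)-5-(3-hydroxyprop-1-en-2-yl)-2-methylcyclohex-2-en-1-one
Conditions: SeO2 (cat.), t-BuOOH, CH2Cl2, rt
Reagents that add atoms: tert-butyl hydroperoxide, CC(C)(C)OO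
Why: Selenium dioxide allylic oxidation (ene reaction, then [2,3]-shift) should hydroxylate the methyl of the electron-rich isopropenyl group (future C19) in preference to the enone; C5 is untouched.

**Step 6**
Reactants: 9 (5R)-5-(3-hydroxyprop-1-en-2-yl)-2-methylcyclohex-2-en-1-one
Product: 10 (5R)-5-[3-(tert-butyldimethylsilyloxy)prop-1-en-2-yl]-2-methylcyclohex-2-en-1-one
Conditions: TBSCl, imidazole, DMF, rt
Reagents that add atoms: tert-butyldimethylsilyl chloride, CC(C)(C)[Si](C)(C)Cl
Why: Silyl ether formation on the primary allylic alcohol; no stereocentre.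

**Step 7**
Reactants: 10 (5R)-5-[3-(tert-butyldimethylsilyloxy)prop-1-en-2-yl]-2-methylcyclohex-2-en-1-one
Product: 12 (5R)-5-[3-(tert-butyldimethylsilyloxy)prop-1-en-2-yl]-2,6-dimethylcyclohex-2-en-1-one (C6 epimers), via lithium dienolate 11 (not isolated)
Conditions: LDA, THF, −78 °C; MeI, −78 → −20 °C
Reagents that add atoms: iodomethane, CI
Why: Kinetic α′-enolate alkylation of the cross-conjugated enone; the new centre (future C10) forms as an epimer mixture that converges on re-enolisation in step 8.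

**Step 8**
Reactants: 12 (5R)-5-[3-(tert-butyldimethylsilyloxy)prop-1-en-2-yl]-2,6-dimethylcyclohex-2-en-1-one (C6 epimers); 2 3-bromoprop-1-ene (allyl bromide)
Product: 14 (5S,6S)-6-allyl-5-[3-(tert-butyldimethylsilyloxy)prop-1-en-2-yl]-2,6-dimethylcyclohex-2-en-1-one, via lithium enolate 13 (not isolated)
Conditions: LDA, THF–DMPU, −78 → 0 °C; allyl bromide, −78 °C → rt
Reagents that add atoms: none
Why: Second enolate alkylation; allyl bromide should approach anti to the adjacent C5 side chain, so the quaternary centre (C10) carries CH3 cis and allyl (C1–C3) trans to that side chain.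

**Step 9**
Reactants: 14 (5S,6S)-6-allyl-5-[3-(tert-butyldimethylsilyloxy)prop-1-en-2-yl]-2,6-dimethylcyclohex-2-en-1-one; 7 3-(2-iodoethyl)-2,5-dihydrofuran
Product: 17 19-(tert-butyldimethylsilyloxy)-15,16-epoxy-3,4-seco-labda-2,4(18),7,13-tetraen-9β-ol, via alkyllithium 15 (not isolated), via alkylcerium dichloride 16 (not isolated)
Conditions: 7, t-BuLi, Et2O–pentane, −78 °C; CeCl3, THF, −78 °C; then 14, −78 → −40 °C
Reagents that add atoms: none
Why: Iodine–lithium exchange, transmetalation to cerium and 1,2-addition to the hindered enone; with the C5 side chain equatorial the C10 methyl is pseudo-axial, so attack anti to it should give C11 α and 9-OH β.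

**Step 10**
Reactants: 17 19-(tert-butyldimethylsilyloxy)-15,16-epoxy-3,4-seco-labda-2,4(18),7,13-tetraen-9β-ol
Product: 19 19-(tert-butyldimethylsilyloxy)-15,16-epoxy-3,4-seco-labda-4(18),7,13-triene-3,9β-diol, via B-alkyl-9-BBN 18 (not isolated)
Conditions: 9-BBN (excess), THF, 0 °C → rt; then NaOH, H2O2, 0 °C
Reagents that add atoms: hydrogen peroxide, OO
Why: Hydroboration–oxidation; 9-BBN should select the monosubstituted allyl alkene over the 1,1-disubstituted and trisubstituted alkenes, placing oxygen on C3; no stereocentre.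

**Step 11**
Reactants: 19 19-(tert-butyldimethylsilyloxy)-15,16-epoxy-3,4-seco-labda-4(18),7,13-triene-3,9β-diol
Product: 20 3-bromo-19-(tert-butyldimethylsilyloxy)-15,16-epoxy-3,4-seco-labda-4(18),7,13-trien-9β-ol
Conditions: CBr4, PPh3, CH2Cl2, 0 °C
Reagents that add atoms: carbon tetrabromide, BrC(Br)(Br)Br
Why: Appel bromination; the primary alcohol should react while the tertiary 9-OH, flanked by two fully substituted carbons, stays free; a primary bromide is chosen because it survives the oxidations ahead.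

**Step 12**
Reactants: 20 3-bromo-19-(tert-butyldimethylsilyloxy)-15,16-epoxy-3,4-seco-labda-4(18),7,13-trien-9β-ol
Product: 22 3-bromo-19-(tert-butyldimethylsilyloxy)-15,16-epoxy-3,4-seco-labda-4(18),13-diene-7β,8β,9β-triol, via osmate ester 21 (not isolated)
Conditions: OsO4, TMEDA, CH2Cl2, −78 °C; then aq. Na2SO3, THF, 50 °C
Reagents that add atoms: osmium tetroxide, O=[Os](=O)(=O)=O
Why: Hydrogen-bond-directed syn-dihydroxylation of the allylic alcohol with OsO4·TMEDA; delivery syn to the 9β-OH and anti to the axial C11 should set C8 (O β, CH3 α) and place O7 β, and the directing effect is relied on for selectivity over the other two alkenes.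

**Step 13**
Reactants: 22 3-bromo-19-(tert-butyldimethylsilyloxy)-15,16-epoxy-3,4-seco-labda-4(18),13-diene-7β,8β,9β-triol
Product: 23 3-bromo-19-(tert-butyldimethylsilyloxy)-15,16-epoxy-8β,9β-dihydroxy-3,4-seco-labda-4(18),13-dien-7-one
Conditions: IBX, DMSO, rt
Reagents that add atoms: none
Why: IBX oxidation of the only secondary alcohol; IBX oxidises 1,2-diols to α-ketols without glycol cleavage, and C8 is not affected.

**Step 14**
Reactants: 23 3-bromo-19-(tert-butyldimethylsilyloxy)-15,16-epoxy-8β,9β-dihydroxy-3,4-seco-labda-4(18),13-dien-7-one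
Product: 24 8β-acetoxy-3-bromo-19-(tert-butyldimethylsilyloxy)-15,16-epoxy-9β-hydroxy-3,4-seco-labda-4(18),13-dien-7-one
Conditions: Ac2O, Et3N, DMAP (cat.), CH2Cl2, rt → 35 °C
Reagents that add atoms: acetic anhydride, CC(=O)OC(C)=O
Why: DMAP-catalysed acylation; the α-ketol hydroxyl at C8 should acylate while the 9-OH between two quaternary carbons is expected to stay free, and masking O8 now prevents it from competing with O9 in step 17.

**Step 15**
Reactants: 24 8β-acetoxy-3-bromo-19-(tert-butyldimethylsilyloxy)-15,16-epoxy-9β-hydroxy-3,4-seco-labda-4(18),13-dien-7-one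
Product: 25 8β-acetoxy-3-bromo-15,16-epoxy-9β,19-dihydroxy-3,4-seco-labda-4(18),13-dien-7-one
Conditions: HF·pyridine, pyridine, THF, 0 °C → rt
Reagents that add atoms: none
Why: Fluoride-mediated desilylation of the primary allylic TBS ether; the acetate, bromide and allylic ether ring tolerate buffered HF.

**Step 16**
Reactants: 25 8β-acetoxy-3-bromo-15,16-epoxy-9β,19-dihydroxy-3,4-seco-labda-4(18),13-dien-7-one
Product: 27 8β-acetoxy-3-bromo-15,16-epoxy-9β-hydroxy-7-oxo-3,4-seco-labda-4(18),13-dien-19-oic acid, via enal 26 (not isolated)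
Conditions: MnO2, CH2Cl2, rt; filter; then NaClO2, NaH2PO4, 2-methylbut-2-ene, t-BuOH–H2O, 0 °C
Reagents that add atoms: sodium chlorite, [Na+].[O-]Cl=O
Why: MnO2 oxidises only the allylic alcohol and the Pinnick oxidation takes the enal to the acrylic acid, with 2-methylbut-2-ene protecting the dihydrofuran alkene from HOCl.

**Step 17**
Reactants: 27 8β-acetoxy-3-bromo-15,16-epoxy-9β-hydroxy-7-oxo-3,4-seco-labda-4(18),13-dien-19-oic acid
Product: 29 (13S,14S)-8β-acetoxy-3-bromo-9β,13:15,16-diepoxy-14-hydroxy-7-oxo-3,4-seco-labd-4(18)-en-19-oic acid, via epoxide 28 (not isolated)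
Conditions: ent-Shi ketone (L-fructose-derived, cat.), Oxone, K2CO3, Bu4NHSO4, MeCN–DMM–aq. buffer (pH ≈ 10), 0 °C; then CSA (cat.), CH2Cl2, rt
Reagents that add atoms: potassium peroxymonosulfate (active component of Oxone), [K+].[O-]S(=O)(=O)OO
Why: Shi asymmetric epoxidation of the only electron-rich alkene, then acid-catalysed 5-exo-tet opening by O9 at the tertiary C13 with inversion; by the spiro transition-state model the L-fructose-derived ketone should give the epoxide face that leads to C13 as in 34 (13S here only because C14 outranks C16), with the 14-OH trans to O9.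

**Step 18**
Reactants: 29 (13S,14S)-8β-acetoxy-3-bromo-9β,13:15,16-diepoxy-14-hydroxy-7-oxo-3,4-seco-labd-4(18)-en-19-oic acid
Product: 30 (13S,14S)-8β-acetoxy-3-bromo-9β,13:15,16-diepoxy-14-hydroxy-7-oxo-3,4-seco-labd-4(18)-en-19,6β-olide
Conditions: PhI(OH)OTs (Koser's reagent), MeCN, 40 °C
Reagents that add atoms: none
Why: Hypervalent-iodine α-oxidative lactonisation of a 5-oxo carboxylic acid; the ketone enolises only toward C6, and the tethered carboxylate can displace the C6 iodane only from its own face, so the γ-lactone should be cis-fused (O6 β, cis to C4).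

**Step 19**
Reactants: 30 (13S,14S)-8β-acetoxy-3-bromo-9β,13:15,16-diepoxy-14-hydroxy-7-oxo-3,4-seco-labd-4(18)-en-19,6β-olide
Product: 32 (13R)-8β-acetoxy-3-bromo-9β,13:15,16-diepoxy-7-oxo-3,4-seco-labda-4(18),14-dien-19,6β-olide, via sulfamate ester 31 (not isolated)
Conditions: Burgess reagent, benzene, rt → 60 °C
Reagents that add atoms: none
Why: Burgess dehydration (syn-elimination of the sulfamate); C13 is quaternary, so only the C15 hydrogens are available and the C14=C15 enol ether should form; C13 is not touched.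

**Step 20**
Reactants: 32 (13R)-8β-acetoxy-3-bromo-9β,13:15,16-diepoxy-7-oxo-3,4-seco-labda-4(18),14-dien-19,6β-olide
Product: 34 (13R)-8β-acetoxy-9β,13:15,16-diepoxy-7-oxolabd-14-en-19,6β-olide (target), via silyl ketene acetal 33 (not isolated)
Conditions: [(Ph3P)CuH]6 (cat.), PhMe2SiH, toluene, 0 °C → rt; then TBAT, THF (high dilution), 0 °C → rt
Reagents that add atoms: none
Why: Copper hydride adds hydride to the unhindered exocyclic C18 of the α-methylene lactone (1,4-hydrosilylation) to give silyl ketene acetal 33, and fluoride then releases the C4 enolate, which displaces the primary bromide at C3. The closest known reaction type is the copper hydride conjugate reduction–enolate alkylation tandem, a hydride-initiated Michael–ring-closure sequence. Ring A (C4, C3, C2, C1, C10, C5) closes in the 6-exo-tet mode with the enolate double bond exocyclic to the new ring. The new quaternary centre C4 is controlled by the cis-fused lactone and the C10 tether: C3 can reach only the enolate face syn to C10, which leaves C19 axial (β, already bound to O6) and C18 equatorial (α) and gives the trans-fused decalin. The step needs hydride delivery to the enoate rather than to the hindered C7 ketone, the tertiary acetate or the enol ether, and C-alkylation faster than proton transfer from C6–H; the soft copper hydride, the base-free regiospecific generation of the enolate, high dilution and the six-membered intramolecular transition state are expected to secure this.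

**Compound list**
1 | prop-2-yn-1-ol | C#CCO | starting material
2 | 3-bromoprop-1-ene (allyl bromide) | C=CCBr | starting material
3 | 3-(prop-2-yn-1-yloxy)prop-1-ene | C=CCOCC#C | intermediate
4 | 3-ethenyl-2,5-dihydrofuran | C=CC1=CCOC1 | intermediate
5 | 9-[2-(2,5-dihydrofuran-3-yl)ethyl]-9-borabicyclo[3.3.1]nonane | C(CC1=CCOC1)B1C2CCCC1CCC2 | intermediate
6 | 2-(2,5-dihydrofuran-3-yl)ethan-1-ol | OCCC1=CCOC1 | intermediate
7 | 3-(2-iodoethyl)-2,5-dihydrofuran | ICCC1=CCOC1 | intermediate
8 | (R)-(−)-carvone, (5R)-2-methyl-5-(prop-1-en-2-yl)cyclohex-2-en-1-one | CC1=CC[C@H](CC1=O)C(C)=C | starting material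
9 | (5R)-5-(3-hydroxyprop-1-en-2-yl)-2-methylcyclohex-2-en-1-one | CC1=CC[C@H](CC1=O)C(=C)CO | intermediate
10 | (5R)-5-[3-(tert-butyldimethylsilyloxy)prop-1-en-2-yl]-2-methylcyclohex-2-en-1-one | CC1=CC[C@H](CC1=O)C(=C)CO[Si](C)(C)C(C)(C)C | intermediate
11 | lithium cross-conjugated dienolate of 10 (C1–OLi, C1=C6) | CC1=CC[C@H](C=C1[O-])C(=C)CO[Si](C)(C)C(C)(C)C.[Li+] | intermediate
12 | (5R)-5-[3-(tert-butyldimethylsilyloxy)prop-1-en-2-yl]-2,6-dimethylcyclohex-2-en-1-one, mixture of C6 epimers | CC1=CC[C@H](C(C)C1=O)C(=C)CO[Si](C)(C)C(C)(C)C | intermediate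
13 | lithium dienolate of 12 (C1–OLi, C1=C6) | CC1=CC[C@H](C(C)=C1[O-])C(=C)CO[Si](C)(C)C(C)(C)C.[Li+] | intermediate
14 | (5S,6S)-6-allyl-5-[3-(tert-butyldimethylsilyloxy)prop-1-en-2-yl]-2,6-dimethylcyclohex-2-en-1-one (allyl trans, 6-CH3 cis to the C5 side chain) | CC1=CC[C@H]([C@](C)(CC=C)C1=O)C(=C)CO[Si](C)(C)C(C)(C)C | intermediate
15 | [2-(2,5-dihydrofuran-3-yl)ethyl]lithium | [Li]CCC1=CCOC1 | intermediate
16 | dichloro[2-(2,5-dihydrofuran-3-yl)ethyl]cerium | Cl[Ce](Cl)CCC1=CCOC1 | intermediate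
17 | 19-(tert-butyldimethylsilyloxy)-15,16-epoxy-3,4-seco-labda-2,4(18),7,13-tetraen-9β-ol | CC1=CC[C@H]([C@](C)(CC=C)[C@]1(O)CCC1=CCOC1)C(=C)CO[Si](C)(C)C(C)(C)C | intermediate
18 | 3-(9-borabicyclo[3.3.1]nonan-9-yl) derivative of 17 (B on C3, C2–C3 saturated) | CC1=CC[C@H]([C@](C)(CCCB2C3CCCC2CCC3)[C@]1(O)CCC1=CCOC1)C(=C)CO[Si](C)(C)C(C)(C)C | intermediate
19 | 19-(tert-butyldimethylsilyloxy)-15,16-epoxy-3,4-seco-labda-4(18),7,13-triene-3,9β-diol | CC1=CC[C@H]([C@](C)(CCCO)[C@]1(O)CCC1=CCOC1)C(=C)CO[Si](C)(C)C(C)(C)C | intermediate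
20 | 3-bromo-19-(tert-butyldimethylsilyloxy)-15,16-epoxy-3,4-seco-labda-4(18),7,13-trien-9β-ol | CC1=CC[C@H]([C@](C)(CCCBr)[C@]1(O)CCC1=CCOC1)C(=C)CO[Si](C)(C)C(C)(C)C | intermediate
21 | cyclic 7β,8β-osmate(VI) ester of 22, TMEDA complex | C[C@]12O[Os](=O)(=O)O[C@H]1C[C@H]([C@](C)(CCCBr)[C@]2(O)CCC1=CCOC1)C(=C)CO[Si](C)(C)C(C)(C)C.CN(C)CCN(C)C | intermediate
22 | 3-bromo-19-(tert-butyldimethylsilyloxy)-15,16-epoxy-3,4-seco-labda-4(18),13-diene-7β,8β,9β-triol | C[C@]1(O)[C@@H](O)C[C@H]([C@](C)(CCCBr)[C@]1(O)CCC1=CCOC1)C(=C)CO[Si](C)(C)C(C)(C)C | intermediate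
23 | 3-bromo-19-(tert-butyldimethylsilyloxy)-15,16-epoxy-8β,9β-dihydroxy-3,4-seco-labda-4(18),13-dien-7-one | C[C@]1(O)C(=O)C[C@H]([C@](C)(CCCBr)[C@]1(O)CCC1=CCOC1)C(=C)CO[Si](C)(C)C(C)(C)C | intermediate
24 | 8β-acetoxy-3-bromo-19-(tert-butyldimethylsilyloxy)-15,16-epoxy-9β-hydroxy-3,4-seco-labda-4(18),13-dien-7-one | CC(=O)O[C@@]1(C)C(=O)C[C@H]([C@](C)(CCCBr)[C@]1(O)CCC1=CCOC1)C(=C)CO[Si](C)(C)C(C)(C)C | intermediate
25 | 8β-acetoxy-3-bromo-15,16-epoxy-9β,19-dihydroxy-3,4-seco-labda-4(18),13-dien-7-one | CC(=O)O[C@@]1(C)C(=O)C[C@H]([C@](C)(CCCBr)[C@]1(O)CCC1=CCOC1)C(=C)CO | intermediate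
26 | 8β-acetoxy-3-bromo-15,16-epoxy-9β-hydroxy-7-oxo-3,4-seco-labda-4(18),13-dien-19-al | CC(=O)O[C@@]1(C)C(=O)C[C@H]([C@](C)(CCCBr)[C@]1(O)CCC1=CCOC1)C(=C)C=O | intermediate
27 | 8β-acetoxy-3-bromo-15,16-epoxy-9β-hydroxy-7-oxo-3,4-seco-labda-4(18),13-dien-19-oic acid | CC(=O)O[C@@]1(C)C(=O)C[C@H]([C@](C)(CCCBr)[C@]1(O)CCC1=CCOC1)C(=C)C(=O)O | intermediate
28 | 8β-acetoxy-3-bromo-13,14:15,16-diepoxy-9β-hydroxy-7-oxo-3,4-seco-labd-4(18)-en-19-oic acid (epoxide oxygen on the face anti to the later C13–O9 bond) | CC(=O)O[C@@]1(C)C(=O)C[C@H]([C@](C)(CCCBr)[C@]1(O)CC[C@@]12COC[C@@H]1O2)C(=C)C(=O)O | intermediate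
29 | (13S,14S)-8β-acetoxy-3-bromo-9β,13:15,16-diepoxy-14-hydroxy-7-oxo-3,4-seco-labd-4(18)-en-19-oic acid (C13 spatially as in 34, 14-OH trans to O9) | CC(=O)O[C@@]1(C)C(=O)C[C@H]([C@](C)(CCCBr)[C@]12CC[C@]1([C@@H](O)COC1)O2)C(=C)C(=O)O | intermediate
30 | (13S,14S)-8β-acetoxy-3-bromo-9β,13:15,16-diepoxy-14-hydroxy-7-oxo-3,4-seco-labd-4(18)-en-19,6β-olide | CC(=O)O[C@@]1(C)C(=O)[C@H]2OC(=O)C(=C)[C@H]2[C@](C)(CCCBr)[C@]12CC[C@]1([C@@H](O)COC1)O2 | intermediate
31 | 14-O-[N-(methoxycarbonyl)sulfamoyl] derivative of 30, triethylammonium salt | CC(=O)O[C@@]1(C)C(=O)[C@H]2OC(=O)C(=C)[C@H]2[C@](C)(CCCBr)[C@]12CC[C@]1([C@@H](OS(=O)(=O)[N-]C(=O)OC)COC1)O2.CC[NH+](CC)CC | intermediate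
32 | (13R)-8β-acetoxy-3-bromo-9β,13:15,16-diepoxy-7-oxo-3,4-seco-labda-4(18),14-dien-19,6β-olide | CC(=O)O[C@@]1(C)C(=O)[C@H]2OC(=O)C(=C)[C@H]2[C@](C)(CCCBr)[C@]12CC[C@]1(C=COC1)O2 | intermediate
33 | O-(dimethylphenylsilyl) ketene acetal of the 18-hydro lactone (C4=C19, C18 = CH3), otherwise as 32 | CC(=O)O[C@@]1(C)C(=O)[C@H]2OC(O[Si](C)(C)c3ccccc3)=C(C)[C@H]2[C@](C)(CCCBr)[C@]12CC[C@]1(C=COC1)O2 | intermediate
34 | (4S,5R,6S,8R,9R,10S,13R)-8β-acetoxy-9β,13:15,16-diepoxy-7-oxolabd-14-en-19,6β-olide (CNP0155227.1) | CC(=O)O[C@@]1(C)C(=O)[C@H]2OC(=O)[C@@]3(C)CCC[C@@](C)([C@@H]23)[C@]12CC[C@]1(C=COC1)O2 | target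

**Totals**
Total step count: 20. Longest linear sequence: 16 steps (steps 5–20, from (R)-carvone); steps 1–4 make the side-chain iodide 7.

**Steps most likely to fail and their fallbacks**

Step 20 (key step). Proton transfer from C6–H (α to the C7 ketone) to the fluoride-liberated C4 enolate, or protodesilylation of 33, may outrun the 6-exo-tet closure and quench the enolate; copper hydride reduction of the C7 carbonyl is a second loss channel. The fallback sets out from 32 and comes back at 34. The ketone is first stored as its own enolate: KHMDS (1 equiv, THF, −78 °C) removes C6–H to give the potassium C6(7)-enolate F1; no C–H acid is left, and acyl migration is blocked because it would need a bridgehead enolate. K-Selectride (−78 °C) then adds hydride to C18, since borohydride conjugate reduction does not touch an enolate and is slow on the hindered tertiary acetate, and gives the dipotassium bis-enolate F2. Warming to 0 °C with DMPU should close ring A by the same 6-exo-tet alkylation at the more reactive lactone enolate. NH4Cl work-up reprotonates C6, which can only occur from the α face once the lactone cage is closed, to give 34. This is the borohydride-initiated Michael–ring-closure with in-situ enolate protection of the ketone.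

Step 17. Facial discrimination by the dioxirane on a 3-alkyl-2,5-dihydrofuran may be insufficient, so that both C13 epimers form; the β-hydroxy ketone may also suffer retro-aldol cleavage at pH 10. The fallback sets out from 27 and comes back at 32. Koser's reagent (as in step 18) lactonises first to 8β-acetoxy-3-bromo-15,16-epoxy-9β-hydroxy-7-oxo-3,4-seco-labda-4(18),13-dien-19,6β-olide F3. A Lewis-base-catalysed enantioselective selenoetherification (N-(phenylseleno)succinimide, chiral BINAM-derived selenophosphoramide catalyst, MsOH, CH2Cl2, −20 °C) then lets O9 open the seleniranium ion at C13 (5-exo, anti addition), giving the 14-phenylselanyl spiro ether F4 with C13 under catalyst control. H2O2/pyridine (0 °C → rt) oxidises selenium, and selenoxide syn-elimination toward C15, the only β-hydrogens, should give 32 directly; this also replaces step 19.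

Step 12. Osmylation may also occur at the dihydrofuran or C4(18) alkenes, or from the α face of C7=C8, if the hydrogen-bond direction is weak for this tertiary alcohol. The fallback sets out from 20 and comes back at 23. VO(acac)2/t-BuOOH (CH2Cl2, 0 °C) epoxidises only the allylic-alcohol alkene, syn to 9-OH, to give the 7β,8β-epoxide F5. Ti(O-i-Pr)4/PhCO2H opens this 2,3-epoxy alcohol at the remote secondary carbon C7 with inversion (C3-selective opening), retaining the 8β C–O bond, to give the 7α-benzoate F6. K2CO3/MeOH removes the benzoate to give the 7α,8β,9β-triol F7, the C7 epimer of 22. IBX/DMSO as in step 13 oxidises C7 and returns 23.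

**Further compounds**
F1 | step 20 | potassium C6(7)-enolate of 32 | CC(=O)O[C@@]1(C)C([O-])=C2OC(=O)C(=C)[C@H]2[C@](C)(CCCBr)[C@]12CC[C@]1(C=COC1)O2.[K+]
F2 | step 20 | dipotassium bis-enolate (C6=C7–O− and C4=C19–O−, C18 = CH3) | CC(=O)O[C@@]1(C)C([O-])=C2OC([O-])=C(C)[C@H]2[C@](C)(CCCBr)[C@]12CC[C@]1(C=COC1)O2.[K+].[K+]
F3 | step 17 | 8β-acetoxy-3-bromo-15,16-epoxy-9β-hydroxy-7-oxo-3,4-seco-labda-4(18),13-dien-19,6β-olide | CC(=O)O[C@@]1(C)C(=O)[C@H]2OC(=O)C(=C)[C@H]2[C@](C)(CCCBr)[C@]1(O)CCC1=CCOC1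
F4 | step 17 | 8β-acetoxy-3-bromo-9β,13:15,16-diepoxy-7-oxo-14-(phenylselanyl)-3,4-seco-labd-4(18)-en-19,6β-olide (Se trans to O9, C13 as in 34) | CC(=O)O[C@@]1(C)C(=O)[C@H]2OC(=O)C(=C)[C@H]2[C@](C)(CCCBr)[C@]12CC[C@]1([C@@H]([Se]c3ccccc3)COC1)O2
F5 | step 12 | 3-bromo-19-(tert-butyldimethylsilyloxy)-7β,8β:15,16-diepoxy-3,4-seco-labda-4(18),13-dien-9β-ol | C[C@]12O[C@H]1C[C@H]([C@](C)(CCCBr)[C@]2(O)CCC1=CCOC1)C(=C)CO[Si](C)(C)C(C)(C)C
F6 | step 12 | 7α-benzoyloxy-3-bromo-19-(tert-butyldimethylsilyloxy)-15,16-epoxy-3,4-seco-labda-4(18),13-diene-8β,9β-diol | C[C@]1(O)[C@H](OC(=O)c2ccccc2)C[C@H]([C@](C)(CCCBr)[C@]1(O)CCC1=CCOC1)C(=C)CO[Si](C)(C)C(C)(C)C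
F7 | step 12 | 3-bromo-19-(tert-butyldimethylsilyloxy)-15,16-epoxy-3,4-seco-labda-4(18),13-diene-7α,8β,9β-triol | C[C@]1(O)[C@H](O)C[C@H]([C@](C)(CCCBr)[C@]1(O)CCC1=CCOC1)C(=C)CO[Si](C)(C)C(C)(C)C
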